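## Retrosynthetic overview

1. Ring B is closed last. The C1–C8a bond comes from an intramolecular Friedel–Crafts attack of ring A on a p-quinone methide made from an acyclic (R)-hydroxy-enal, and the C2 centre steers C1 to trans.
2. The C3=C4 enal double bond comes from an amine-catalysed aldol condensation of syringaldehyde with an (R)-γ-lactol.
3. Key disconnection: the CH2–O bond of the γ-lactone behind that lactol, whose oxygen ends as the CH2OH oxygen. It is made by catalytic enantioselective Baeyer–Villiger oxygen insertion into a prochiral 3-benzylcyclobutanone, and this step alone sets the absolute configuration.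
4. The cyclobutanone comes from a dichloroketene [2+2] cycloaddition to O-acetylated 4-allyl-2,6-dimethoxyphenol.
5. Ring order: cyclobutanone, then γ-lactone by ring expansion, then lactol (opened during the condensation), then carbocycle B.

Assumption: the sense of induction of the new catalyst in step 3 cannot be predicted. The catalyst antipode that gives (R)-6 is picked after one test run, since both BINOL antipodes are available.

Locants: C1 to C8a are those of the 1,2-dihydronaphthalene. Ring A is the fused arene, ring B the new carbocycle and ring C the pendant aryl group.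

## Route

Step 1
Reactants: 1 methoxyeugenol (4-allyl-2,6-dimethoxyphenol)
Product: 2 methoxyeugenol acetate (4-allyl-2,6-dimethoxyphenyl acetate)
Conditions: Ac2O (1.2 equiv), pyridine, 0 °C to rt
Reagents that add atoms: acetic anhydride CC(=O)OC(C)=O
Why: Standard O-acylation of a phenol, which masks the OH that would otherwise add to the ketene in step 2 and shields ring C from the peroxide in step 3, with no stereocentre involved.

Step 2
Reactants: 2 methoxyeugenol acetate
Product: 4 prochiral ketone 3-(4-acetoxy-3,5-dimethoxybenzyl)cyclobutanone, via dichlorocyclobutanone 3 (not isolated)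
Conditions: Cl3CCOCl (2 equiv), Zn–Cu couple, Et2O, 35 °C; then Zn dust, AcOH, rt to 60 °C
Reagents that add atoms: trichloroacetyl chloride ClC(=O)C(Cl)(Cl)Cl
Why: A thermal [2+2] ketene–alkene cycloaddition of dichloroketene made in the flask joins the ketene carbonyl carbon to the terminal CH2 of the allyl group to give 3, and zinc/acetic acid reductive dechlorination then leaves the achiral but prochiral ketone 4, a sequence well proven on allylarenes.

Step 3
Reactants: 4 prochiral ketone 3-(4-acetoxy-3,5-dimethoxybenzyl)cyclobutanone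
Product: 6 (4R)-4-(4-acetoxy-3,5-dimethoxybenzyl)dihydrofuran-2(3H)-one, via Criegee perhydrate 5 (not isolated)
Conditions: confined imidodiphosphoric acid built from two 3,3'-di(1-pyrenyl)-H8-BINOL units (5 mol%), 30% aq H2O2 (1.5 equiv), CHCl3, −40 °C
Reagents that add atoms: hydrogen peroxide OO
Why: Proposed new method: an organocatalytic Baeyer–Villiger desymmetrisation in which the bifunctional O=P–NH–P=O site of a confined imidodiphosphoric acid hydrogen-bonds ketone 4 and H2O2 together and forms Criegee perhydrate 5 inside a narrow chiral cleft, where the aryl acetate stacks on a pyrenyl wall and locks the ring pucker so that only one of the two enantiotopic CH2–C(=O) bonds can lie antiperiplanar to the O–O bond and migrate (strain release makes this fast at −40 °C), which forges the CH2–O bond that survives as the CH2OH oxygen of the target and sets its C2 centre as R; the closest known reaction types are the chiral phosphoric acid/H2O2 Baeyer–Villiger oxidation of 3-arylcyclobutanones, which gives only moderate ee with flexible 3-benzyl groups, and the H2O2 sulfoxidation run with confined imidodiphosphoric acids.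

Step 4
Reactants: 6 (4R)-4-(4-acetoxy-3,5-dimethoxybenzyl)dihydrofuran-2(3H)-one
Product: 7 (4R)-4-(4-hydroxy-3,5-dimethoxybenzyl)tetrahydrofuran-2-ol (anomer mixture)
Conditions: iBu2AlH (3.3 equiv), CH2Cl2, −78 °C; aq potassium sodium tartrate
Reagents that add atoms: none
Why: Partial lactone reduction stops at the lactol because the cyclic aluminium hemiacetal is stable at −78 °C, two further hydrides cleave the aryl acetate so no separate deprotection is needed, the C4 centre is untouched and the new anomeric carbon is an inconsequential mixture.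

Step 5
Reactants: 7 (4R)-4-(4-hydroxy-3,5-dimethoxybenzyl)tetrahydrofuran-2-ol; 8 syringaldehyde (4-hydroxy-3,5-dimethoxybenzaldehyde, 1.5 equiv)
Product: 9 (2E)-2-[(2R)-1-hydroxy-3-(4-hydroxy-3,5-dimethoxyphenyl)propan-2-yl]-3-(4-hydroxy-3,5-dimethoxyphenyl)prop-2-enal
Conditions: pyrrolidine (30 mol%), AcOH (30 mol%), iPrOH, 4 Å MS, 50 °C, Ar
Reagents that add atoms: none
Why: In this amine-catalysed cross-aldol (Mannich-type) condensation pyrrolidine opens lactol 7 to its enamine, whose low standing concentration curbs self-condensation, and converts 8 into an iminium ion that stays electrophilic despite the free phenol (the activation used in Knoevenagel–Doebner reactions of 8), loss of the amine then gives the thermodynamically preferred E-enal with ring A cis to the side chain as ring closure needs, and the R centre is not enolisable and is kept.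

Step 6
Reactants: 9 (2E)-2-[(2R)-1-hydroxy-3-(4-hydroxy-3,5-dimethoxyphenyl)propan-2-yl]-3-(4-hydroxy-3,5-dimethoxyphenyl)prop-2-enal
Product: 11 target (1S,2R)-7-hydroxy-1-(4-hydroxy-3,5-dimethoxyphenyl)-2-(hydroxymethyl)-6,8-dimethoxy-1,2-dihydronaphthalene-3-carbaldehyde, via p-quinone methide 10 (not isolated)
Conditions: DDQ (1.0 equiv, slow addition), CH2Cl2–THF 4:1, −20 °C; then CF3CO2H (10 mol%), −20 to 0 °C
Reagents that add atoms: none
Why: Dehydrogenation of the electron-rich 4-alkyl-2,6-dimethoxyphenol (ring C) by DDQ gives p-quinone methide 10, the enal-conjugated phenol of ring A being much harder to oxidise, and an acid-promoted intramolecular Friedel–Crafts 1,6-addition of the ring A carbon that is ortho and para to its two methoxy groups closes ring B, the R centre holding CH2OH pseudo-axial so that ring C ends on the opposite face (trans, 1S) as in the oxidative dimerisation of sinapate esters to trans-thomasidioates.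

## Compound list

1 | methoxyeugenol (4-allyl-2,6-dimethoxyphenol) | C=CCc1cc(OC)c(O)c(OC)c1 | starting material
2 | 4-allyl-2,6-dimethoxyphenyl acetate | C=CCc1cc(OC)c(OC(C)=O)c(OC)c1 | intermediate
3 | rac-2,2-dichloro-3-(4-acetoxy-3,5-dimethoxybenzyl)cyclobutanone (not isolated) | CC(=O)Oc1c(OC)cc(CC2CC(=O)C2(Cl)Cl)cc1OC | intermediate
4 | 3-(4-acetoxy-3,5-dimethoxybenzyl)cyclobutanone (achiral, prochiral) | CC(=O)Oc1c(OC)cc(CC2CC(=O)C2)cc1OC | intermediate
5 | Criegee perhydrate, 1-hydroperoxy-3-(4-acetoxy-3,5-dimethoxybenzyl)cyclobutan-1-ol (not isolated) | CC(=O)Oc1c(OC)cc(CC2CC(O)(OO)C2)cc1OC | intermediate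
6 | (4R)-4-(4-acetoxy-3,5-dimethoxybenzyl)dihydrofuran-2(3H)-one | O=C1C[C@@H](Cc2cc(OC)c(OC(C)=O)c(OC)c2)CO1 | intermediate
7 | (4R)-4-(4-hydroxy-3,5-dimethoxybenzyl)tetrahydrofuran-2-ol, anomer mixture | OC1C[C@@H](Cc2cc(OC)c(O)c(OC)c2)CO1 | intermediate
8 | syringaldehyde | COc1cc(C=O)cc(OC)c1O | starting material
9 | (2E)-2-[(2R)-1-hydroxy-3-(4-hydroxy-3,5-dimethoxyphenyl)propan-2-yl]-3-(4-hydroxy-3,5-dimethoxyphenyl)prop-2-enal | O=C/C(=C/c1cc(OC)c(O)c(OC)c1)[C@@H](Cc1cc(OC)c(O)c(OC)c1)CO | intermediate
10 | p-quinone methide of 9 (ring C oxidised, R centre and E-enal kept, not isolated) | COC1=CC(=C[C@@H](CO)/C(C=O)=C\c2cc(OC)c(O)c(OC)c2)C=C(OC)C1=O | intermediate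
11 | (1S,2R)-7-hydroxy-1-(4-hydroxy-3,5-dimethoxyphenyl)-2-(hydroxymethyl)-6,8-dimethoxy-1,2-dihydronaphthalene-3-carbaldehyde (trans) | COc1cc([C@H]2c3c(cc(OC)c(O)c3OC)C=C(C=O)[C@@H]2CO)cc(OC)c1O | target

## Step count and risks

Total step count: 6. Longest linear sequence: 6 steps (1 to 11). Compound 8 enters in step 5.

**Step 3 (the new step).**
- Risk: low ee for the flexible benzyl group, or slow turnover of the acid in the presence of water.
- The fallback uses known chemistry, sets out from 4 and comes back at 7.
- 30% H2O2 in AcOH at 0 °C gives the racemic lactone F1.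
- Heating F1 with (R)-1-phenylethylamine in toluene opens the lactone and removes the acetate.
- This gives the (3R)-hydroxy amide F2 and its (3S) diastereomer F3, which are separated by crystallisation or chromatography.
- 2 M H2SO4 in dioxane at reflux relactonises F2 to the free-phenol lactone F4.
- iBu2AlH at −78 °C reduces F4 to 7.

**Step 5.**
- Risk: the phenolic aldehyde reacts sluggishly, 7 self-condenses, or the γ-hydroxy-enal dehydrates to a furan.
- The fallback moves the C=C formation to the lactone stage. It sets out from 6 (and uses 8) and comes back at 9.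
- K2CO3 in MeOH gives the free-phenol lactone F4, and tBuMe2SiCl with imidazole gives the silyl ether lactone F5.
- Compound 8 is silylated in the same way to the silyl ether aldehyde F6.
- The LiN(iPr)2 enolate of F5 adds to F6, anti to the benzyl group, to give the aldol adduct F7.
- Catalytic TsOH in toluene dehydrates F7 to the (E)-arylidene lactone F8.
- iBu2AlH at −78 °C gives the bis-silyl hydroxy-enal F9.
- Bu4NF with AcOH frees both phenols to give 9.

**Step 6.**
- Risk: DDQ over-oxidises the doubly benzylic C1–H of 11 to the arylnaphthalene. Alternatively, 10 tautomerises to the achiral dienal, which costs yield rather than ee because that dienal does not cyclise under these mild conditions.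
- The fallback separates the oxidation from the ring closure, so the product never meets the oxidant. It sets out from 9 and comes back at 11.
- DDQ (1.0 equiv) in MeOH–CH2Cl2 traps the quinone methide as the benzylic methyl ether F10, an epimer mixture at the new carbon, which is isolated.
- CF3CO2H in CH2Cl2 at −20 °C ionises F10 and gives the same trans-selective Friedel–Crafts closure to 11. This is the reaction type that turns 7-hydroxylignans into aryltetralins.

## Further compounds

F1 | step 3 | rac-4-(4-acetoxy-3,5-dimethoxybenzyl)dihydrofuran-2(3H)-one | CC(=O)Oc1c(OC)cc(CC2COC(=O)C2)cc1OC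
F2 | step 3 | (3R)-4-hydroxy-3-(4-hydroxy-3,5-dimethoxybenzyl)-N-[(1R)-1-phenylethyl]butanamide | C[C@@H](NC(=O)C[C@@H](Cc1cc(OC)c(O)c(OC)c1)CO)c1ccccc1
F3 | step 3 | (3S)-4-hydroxy-3-(4-hydroxy-3,5-dimethoxybenzyl)-N-[(1R)-1-phenylethyl]butanamide | C[C@@H](NC(=O)C[C@H](Cc1cc(OC)c(O)c(OC)c1)CO)c1ccccc1
F4 | step 3 | (4R)-4-(4-hydroxy-3,5-dimethoxybenzyl)dihydrofuran-2(3H)-one | O=C1C[C@@H](Cc2cc(OC)c(O)c(OC)c2)CO1
F5 | step 5 | (4R)-4-[4-(tert-butyldimethylsilyloxy)-3,5-dimethoxybenzyl]dihydrofuran-2(3H)-one | O=C1C[C@@H](Cc2cc(OC)c(O[Si](C)(C)C(C)(C)C)c(OC)c2)CO1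
F6 | step 5 | 4-(tert-butyldimethylsilyloxy)-3,5-dimethoxybenzaldehyde | COc1cc(C=O)cc(OC)c1O[Si](C)(C)C(C)(C)C
F7 | step 5 | (3S,4R)-trans aldol adduct, 3-[aryl(hydroxy)methyl]-4-(arylmethyl)dihydrofuran-2(3H)-one with both aryl groups 4-silyloxy-3,5-dimethoxyphenyl, epimers at the carbinol carbon | O=C1OC[C@H](Cc2cc(OC)c(O[Si](C)(C)C(C)(C)C)c(OC)c2)[C@H]1C(O)c1cc(OC)c(O[Si](C)(C)C(C)(C)C)c(OC)c1
F8 | step 5 | (3E,4R)-3-arylidene-4-(arylmethyl)dihydrofuran-2(3H)-one, both aryl groups 4-silyloxy-3,5-dimethoxyphenyl | O=C1OC[C@H](Cc2cc(OC)c(O[Si](C)(C)C(C)(C)C)c(OC)c2)/C1=C\c1cc(OC)c(O[Si](C)(C)C(C)(C)C)c(OC)c1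
F9 | step 5 | bis(tert-butyldimethylsilyl) ether of 9 | O=C/C(=C/c1cc(OC)c(O[Si](C)(C)C(C)(C)C)c(OC)c1)[C@@H](Cc1cc(OC)c(O[Si](C)(C)C(C)(C)C)c(OC)c1)CO
F10 | step 6 | benzylic methyl ether of 9 (OMe on the CH next to ring C, epimer mixture there, R centre and E-enal kept) | O=C/C(=C/c1cc(OC)c(O)c(OC)c1)[C@@H](C(OC)c1cc(OC)c(O)c(OC)c1)CO
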